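**Retrosynthetic overview**
1. Quinic acid numbering is used: C1 is the carbinol carbon bearing carboxyl C7, C2 and C6 are the ring methylenes, C3 carries the free OH, and C4 and C5 carry the esters. The last disconnections are the two p-coumaroyl esters at O4 and O5 (double Steglich esterification, phenols masked as tert-butyl ethers) and one acidolysis of all protecting groups.
2. Enabling feature: within the single cyclohexane ring, the chain O5–C5–C6–C1(OH)–C7(=O) is a γ-oxygenated α-hydroxy acid. C6 is therefore the β-carbon of a latent acrylate (C6=C1–C7) and C5 is a latent aldehyde.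
3. Key disconnection C5–C6 (together with C1–O1): an acyclic aldehyde–acrylate is closed reductively with SmI2 and oxygenated at C1 in the same flask. This creates the ring, C5 and the fully substituted C1.
4. The acyclic precursor comes from a Barbier union at C2–C3 of (S)-glyceraldehyde acetonide (C3–C5, source of the C4 stereocentre) with tert-butyl 2-(bromomethyl)acrylate (C1, C2, C6, C7). O3 is marked with TBS and O4 with TES.
5. Ring order: only the cyclohexane is built (step 6). The dioxolane of the starting material is opened before that.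

Key step: step 6

Assumption: (S)-glyceraldehyde acetonide is taken as purchasable and is distilled just before use, because it hydrates and oligomerises on storage.

Step 1
Reactants: 1 (S)-glyceraldehyde acetonide; 2 tert-butyl 2-(bromomethyl)acrylate
Product: 4 tert-butyl (4R)-4-[(4S)-2,2-dimethyl-1,3-dioxolan-4-yl]-4-hydroxy-2-methylidenebutanoate, via allylzinc bromide 3 (not isolated)
Conditions: Zn dust, THF/sat. aq. NH4Cl, 0 °C to rt
Reagents that add atoms: none
Why: Aqueous Barbier-type 2-(alkoxycarbonyl)allylation in which allylzinc 3 attacks the aldehyde under polar Felkin–Anh control, anti to the dioxolane C–O bond, so that the new C3 carbinol should form anti to C4 (4R), the bulky tert-butyl ester holding back lactonisation.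

Step 2
Reactants: 4 tert-butyl (4R)-4-[(4S)-2,2-dimethyl-1,3-dioxolan-4-yl]-4-hydroxy-2-methylidenebutanoate
Product: 5 tert-butyl (4R)-4-[(tert-butyldimethylsilyl)oxy]-4-[(4S)-2,2-dimethyl-1,3-dioxolan-4-yl]-2-methylidenebutanoate
Conditions: TBSCl, imidazole, DMAP (cat.), DMF, rt
Reagents that add atoms: tert-butyldimethylsilyl chloride, CC(C)(C)[Si](C)(C)Cl
Why: Routine silyl ether formation on the only free hydroxyl, which marks O3 as the oxygen that must stay unacylated and touches no stereocentre.

Step 3
Reactants: 5 tert-butyl (4R)-4-[(tert-butyldimethylsilyl)oxy]-4-[(4S)-2,2-dimethyl-1,3-dioxolan-4-yl]-2-methylidenebutanoate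
Product: 6 tert-butyl (4R,5S)-4-[(tert-butyldimethylsilyl)oxy]-5,6-dihydroxy-2-methylidenehexanoate
Conditions: AcOH/H2O (4:1), rt
Reagents that add atoms: none
Why: Acid-catalysed acetal hydrolysis, in which the terminal isopropylidene acetal should cleave well before the hindered secondary TBS ether or the tert-butyl ester.

Step 4
Reactants: 6 tert-butyl (4R,5S)-4-[(tert-butyldimethylsilyl)oxy]-5,6-dihydroxy-2-methylidenehexanoate
Product: 7 tert-butyl (4R,5S)-4-[(tert-butyldimethylsilyl)oxy]-2-methylidene-5,6-bis[(triethylsilyl)oxy]hexanoate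
Conditions: TESCl, imidazole, CH2Cl2, 0 °C
Reagents that add atoms: chlorotriethylsilane, CC[Si](Cl)(CC)CC
Why: Routine silyl ether formation that masks both new hydroxyls by a group markedly more labile than TBS, so that O4 can later be freed without touching O3.

Step 5
Reactants: 7 tert-butyl (4R,5S)-4-[(tert-butyldimethylsilyl)oxy]-2-methylidene-5,6-bis[(triethylsilyl)oxy]hexanoate
Product: 8 tert-butyl (4R,5R)-4-[(tert-butyldimethylsilyl)oxy]-2-methylidene-6-oxo-5-[(triethylsilyl)oxy]hexanoate
Conditions: (COCl)2, DMSO, CH2Cl2, −78 to −35 °C; Et3N, −78 to 0 °C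
Reagents that add atoms: none
Why: Swern oxidation run directly on the bis-silyl ether, a known chemoselective variant in which only the unhindered primary triethylsilyl ether is cleaved and oxidised by the activated sulfoxide, the low temperature guarding the α-stereocentre C4.

Step 6
Reactants: 8 tert-butyl (4R,5R)-4-[(tert-butyldimethylsilyl)oxy]-2-methylidene-6-oxo-5-[(triethylsilyl)oxy]hexanoate
Product: 10 tert-butyl 3-O-(tert-butyldimethylsilyl)-4-O-(triethylsilyl)-(−)-quinate (O1, O3 and O4 on one ring face, O5 and the ester on the other), via samarium alkoxide enolate 9 (not isolated)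
Conditions: SmI2 (2.2 equiv), THF, high dilution, no proton source, −78 to −40 °C; then 2-(phenylsulfonyl)-3-phenyloxaziridine, −78 °C; cold pH 7 buffer quench
Reagents that add atoms: 2-(phenylsulfonyl)-3-phenyloxaziridine, O=S(=O)(c1ccccc1)N1OC1c1ccccc1
Why: Proposed new method: divalent samarium reduces the aldehyde of 8 to a ketyl at C5 that adds to the terminal acrylate carbon C6, the resulting C1 radical takes up a second electron, and because no proton source is present the trivalent samarium enolate 9 should survive until the N-sulfonyloxaziridine transfers oxygen to C1. The closest known reactions are the SmI2 reductive coupling of aldehydes with acrylates to γ-hydroxy esters (ketyl–olefin coupling), radical closures onto 2-substituted acrylates and the oxaziridine hydroxylation of lithium or potassium ester enolates, so only their union through a samarium enolate is new. The cyclohexane closes in the 6-endo-trig mode, which should beat 5-exo because the nucleophilic ketyl attacks the unsubstituted β-carbon and thereby gives the ester-stabilised tertiary radical. C5 is set in a chair in which the samarium-bound O5 stands anti to the C4 silyl ether (dipole minimisation) and the C3 silyl ether is equatorial, whereas the C5 epimer would need a gauche O4/O5 pair or a 1,3-diaxial O3/O5 contact, so O5 should end trans to O4. C1 is set because the axial O5–samarium alkoxide can bind the enolate oxygen and cover the face of C1 syn to O5, so oxygen should arrive from the opposite face and leave the ester cis to O5 and O1 cis to O3, as in quinic acid. The step needs aldehyde-over-ester chemoselectivity, retention of the α-silyloxy group and no lactonisation, which are served by the fast intramolecular capture of the ketyl, the poor leaving ability of a silyloxide, and the bulky tert-butyl ester combined with a cold quench.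

Step 7
Reactants: 10 tert-butyl 3-O-(tert-butyldimethylsilyl)-4-O-(triethylsilyl)-(−)-quinate
Product: 11 tert-butyl 3-O-(tert-butyldimethylsilyl)-(−)-quinate (free OH at C1, C4 and C5)
Conditions: PPTS (cat.), MeOH/CH2Cl2, 0 °C
Reagents that add atoms: none
Why: Acid-catalysed methanolysis of a silyl ether, selective because a secondary TES ether solvolyses far faster than the TBS ether, while the tert-butyl ester is too hindered to lactonise onto O5.

Step 8
Reactants: 12 4-tert-butoxybenzaldehyde; 13 malonic acid
Product: 15 (E)-3-(4-tert-butoxyphenyl)prop-2-enoic acid, via arylidenemalonic acid 14 (not isolated)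
Conditions: pyridine, piperidine (cat.), 90 °C
Reagents that add atoms: none
Why: Knoevenagel–Doebner condensation, in which arylidenemalonic acid 14 loses CO2 in hot pyridine to give the thermodynamically favoured E acid and the aryl tert-butyl ether is inert to base.

Step 9
Reactants: 11 tert-butyl 3-O-(tert-butyldimethylsilyl)-(−)-quinate; 15 (E)-3-(4-tert-butoxyphenyl)prop-2-enoic acid
Product: 16 tert-butyl 3-O-(tert-butyldimethylsilyl)-4,5-bis-O-[(E)-3-(4-tert-butoxyphenyl)prop-2-enoyl]-(−)-quinate
Conditions: 15 (2.6 equiv), DCC, DMAP, CH2Cl2, 0 °C to rt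
Reagents that add atoms: none
Why: Double Steglich esterification of the two equatorial secondary hydroxyls, selective because the tertiary C1 hydroxyl beside the tert-butyl ester is far less accessible and O3 is silylated, no stereocentre being involved.

Step 10
Reactants: 16 tert-butyl 3-O-(tert-butyldimethylsilyl)-4,5-bis-O-[(E)-3-(4-tert-butoxyphenyl)prop-2-enoyl]-(−)-quinate
Product: 17 target
Conditions: TFA/H2O (9:1), 0 °C to rt
Reagents that add atoms: none
Why: One acidolysis (alkyl–oxygen cleavage of the tert-butyl ester and of both aryl tert-butyl ethers, hydrolysis of the TBS ether) frees the acid, the phenols and the C3 hydroxyl, and the acidic medium avoids the base-promoted acyl migration and leaves the cinnamate geometry and all stereocentres untouched.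

**Compound list**
1 | (S)-glyceraldehyde acetonide, (4S)-2,2-dimethyl-1,3-dioxolane-4-carbaldehyde | CC1(C)O[C@@H](CO1)C=O | starting material
2 | tert-butyl 2-(bromomethyl)acrylate | C=C(CBr)C(=O)OC(C)(C)C | starting material
3 | [2-(tert-butoxycarbonyl)allyl]zinc bromide | C=C(C[Zn]Br)C(=O)OC(C)(C)C | intermediate
4 | tert-butyl (4R)-4-[(4S)-2,2-dimethyl-1,3-dioxolan-4-yl]-4-hydroxy-2-methylidenebutanoate | CC1(C)O[C@@H](CO1)[C@H](O)CC(=C)C(=O)OC(C)(C)C | intermediate
5 | tert-butyl (4R)-4-[(tert-butyldimethylsilyl)oxy]-4-[(4S)-2,2-dimethyl-1,3-dioxolan-4-yl]-2-methylidenebutanoate | CC1(C)O[C@@H](CO1)[C@H](O[Si](C)(C)C(C)(C)C)CC(=C)C(=O)OC(C)(C)C | intermediate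
6 | tert-butyl (4R,5S)-4-[(tert-butyldimethylsilyl)oxy]-5,6-dihydroxy-2-methylidenehexanoate | O[C@@H](CO)[C@H](O[Si](C)(C)C(C)(C)C)CC(=C)C(=O)OC(C)(C)C | intermediate
7 | tert-butyl (4R,5S)-4-[(tert-butyldimethylsilyl)oxy]-2-methylidene-5,6-bis[(triethylsilyl)oxy]hexanoate | CC[Si](CC)(CC)O[C@@H](CO[Si](CC)(CC)CC)[C@H](O[Si](C)(C)C(C)(C)C)CC(=C)C(=O)OC(C)(C)C | intermediate
8 | tert-butyl (4R,5R)-4-[(tert-butyldimethylsilyl)oxy]-2-methylidene-6-oxo-5-[(triethylsilyl)oxy]hexanoate | CC[Si](CC)(CC)O[C@@H](C=O)[C@H](O[Si](C)(C)C(C)(C)C)CC(=C)C(=O)OC(C)(C)C | intermediate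
9 | cyclised bis(diiodosamarium) species: O5 alkoxide and C1=C7 ester enolate, both on trivalent samarium | CC[Si](CC)(CC)O[C@@H]1[C@H](O[Si](C)(C)C(C)(C)C)CC(=C(OC(C)(C)C)O[Sm](I)I)C[C@H]1O[Sm](I)I | intermediate
10 | tert-butyl 3-O-(tert-butyldimethylsilyl)-4-O-(triethylsilyl)-(−)-quinate | CC[Si](CC)(CC)O[C@@H]1[C@H](O[Si](C)(C)C(C)(C)C)C[C@@](O)(C(=O)OC(C)(C)C)C[C@H]1O | intermediate
11 | tert-butyl 3-O-(tert-butyldimethylsilyl)-(−)-quinate | O[C@@H]1[C@H](O[Si](C)(C)C(C)(C)C)C[C@@](O)(C(=O)OC(C)(C)C)C[C@H]1O | intermediate
12 | 4-tert-butoxybenzaldehyde | CC(C)(C)Oc1ccc(C=O)cc1 | starting material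
13 | malonic acid | OC(=O)CC(=O)O | starting material
14 | 2-(4-tert-butoxybenzylidene)malonic acid | CC(C)(C)Oc1ccc(C=C(C(=O)O)C(=O)O)cc1 | intermediate
15 | (E)-3-(4-tert-butoxyphenyl)prop-2-enoic acid | CC(C)(C)Oc1ccc(/C=C/C(=O)O)cc1 | intermediate
16 | tert-butyl 3-O-(tert-butyldimethylsilyl)-4,5-bis-O-[(E)-3-(4-tert-butoxyphenyl)prop-2-enoyl]-(−)-quinate | O=C(/C=C/c1ccc(OC(C)(C)C)cc1)O[C@@H]1[C@H](O[Si](C)(C)C(C)(C)C)C[C@@](O)(C(=O)OC(C)(C)C)C[C@H]1OC(=O)/C=C/c1ccc(OC(C)(C)C)cc1 | intermediate
17 | target | O=C(/C=C/c1ccc(O)cc1)O[C@@H]1[C@H](O)C[C@@](O)(C(=O)O)C[C@H]1OC(=O)/C=C/c1ccc(O)cc1 | target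

Total step count: 10. Longest linear sequence: 9 steps (steps 1–7, 9 and 10).

**Steps most likely to fail**

Step 6 (Proposed new method).
- What may go wrong: the samarium enolate may be protonated or self-condense before oxygen transfer. Oxygen may be delivered to the wrong face of C1. The ketyl may lose the α-silyloxy group, or the tert-butyl ester may be lost by lactonisation onto O5.
- The fallback uses known reaction types, sets out from 5 and comes back at 11. It completes C1 before ring closure and makes the same C5–C6 bond by a polar nitroaldol closure.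
- Ozonolysis of the acrylate of 5 (O3, CH2Cl2, −78 °C; Me2S) should give the α-keto ester F1. A catalytic asymmetric Henry reaction with nitromethane should then give the tertiary nitro alcohol F2. The conditions are Cu(OTf)2, Et3N and the tBu-box ligand antipode that directs the nitronate to the face giving the 2S centre.
- Aqueous acetic acid should free the nitro triol F3. TEMPO/PhI(OAc)2 should oxidise only its primary alcohol to the nitro aldehyde F4.
- On addition of a catalytic amine base, F4 should close by an intramolecular Henry reaction, the classical carbocyclisation of 6-deoxy-6-nitrohexoses. This gives the nitrocyclitol F5, and equilibration should place O5 and the nitro group equatorial.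
- Radical denitration (Bu3SnH, AIBN, toluene, reflux) should remove the activating group and deliver 11.

Step 9.
- What may go wrong: acylation may stay incomplete at O4, which is crowded by the neighbouring TBS ether and the first ester. The activated acid may rearrange to the N-acylurea, and forcing conditions may acylate O1.
- The fallback sets out from 11 and comes back at 16. It builds the cinnamates on the ring instead of attaching them whole.
- Heating 11 with 2,2-dimethyl-1,3-dioxane-4,6-dione in toluene should acylate O4 and O5 with the small malonyl unit and give the bis(hydrogen malonate) F6.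
- A double Knoevenagel–Doebner condensation of F6 with aldehyde 12 (pyridine, piperidine cat.) should then give 16.

Step 5.
- What may go wrong: the two TES ethers may be poorly discriminated. C4 may epimerise, or silyloxide may be lost by β-elimination during the amine stage.
- The fallback sets out from 6, bypasses 7 and comes back at 8. It reverses the order of protection and oxidation.
- TEMPO/PhI(OAc)2 should oxidise only the primary hydroxyl of 6 under near-neutral conditions to the α-hydroxy aldehyde F7.
- Immediate silylation (TESCl, imidazole, CH2Cl2, 0 °C) should convert F7 into 8.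

**Further compounds**
F1 | step 6 | tert-butyl (4R)-4-[(tert-butyldimethylsilyl)oxy]-4-[(4S)-2,2-dimethyl-1,3-dioxolan-4-yl]-2-oxobutanoate | CC1(C)O[C@@H](CO1)[C@H](O[Si](C)(C)C(C)(C)C)CC(=O)C(=O)OC(C)(C)C
F2 | step 6 | tert-butyl (2S,4R)-4-[(tert-butyldimethylsilyl)oxy]-4-[(4S)-2,2-dimethyl-1,3-dioxolan-4-yl]-2-hydroxy-2-(nitromethyl)butanoate | CC1(C)O[C@@H](CO1)[C@H](O[Si](C)(C)C(C)(C)C)C[C@@](O)(C(=O)OC(C)(C)C)C[N+](=O)[O-]
F3 | step 6 | tert-butyl (2S,4R,5S)-4-[(tert-butyldimethylsilyl)oxy]-2,5,6-trihydroxy-2-(nitromethyl)hexanoate | O[C@@H](CO)[C@H](O[Si](C)(C)C(C)(C)C)C[C@@](O)(C(=O)OC(C)(C)C)C[N+](=O)[O-]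
F4 | step 6 | tert-butyl (2S,4R,5R)-4-[(tert-butyldimethylsilyl)oxy]-2,5-dihydroxy-2-(nitromethyl)-6-oxohexanoate | O[C@@H](C=O)[C@H](O[Si](C)(C)C(C)(C)C)C[C@@](O)(C(=O)OC(C)(C)C)C[N+](=O)[O-]
F5 | step 6 | tert-butyl 3-O-(tert-butyldimethylsilyl)-6-nitro-(−)-quinate (nitro group equatorial, trans to O5) | O[C@@H]1[C@H](O[Si](C)(C)C(C)(C)C)C[C@@](O)(C(=O)OC(C)(C)C)[C@H]([N+](=O)[O-])[C@H]1O
F6 | step 9 | tert-butyl 3-O-(tert-butyldimethylsilyl)-4,5-bis-O-(carboxyacetyl)-(−)-quinate | O=C(O)CC(=O)O[C@@H]1[C@H](O[Si](C)(C)C(C)(C)C)C[C@@](O)(C(=O)OC(C)(C)C)C[C@H]1OC(=O)CC(=O)O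
F7 | step 5 | tert-butyl (4R,5R)-4-[(tert-butyldimethylsilyl)oxy]-5-hydroxy-2-methylidene-6-oxohexanoate | O[C@@H](C=O)[C@H](O[Si](C)(C)C(C)(C)C)CC(=C)C(=O)OC(C)(C)C
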